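## Retrosynthetic overview

1. The target is cut at the C12–C13 bond of the ethylene bridge: a C13 radical from γ-lactone 24 (oxepane–cyclohexane half, one sacrificial carboxyl carbon) adds to the exocyclic 1,3-diene 11 (hydroazulene half), and the same step sets C11.
2. 24 ⇒ enol-ether epoxide/AlMe3 ⇒ enol-ether RCM ⇒ isopropenyl ether made by Criegee oxygen insertion into the C21–CMe2 bond ⇒ ring-opened conjugate adduct of (1S,5S)-verbenone (C15 from the conjugate addition; C24 and the lactone from an equatorial MeMgBr addition).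
3. 11 ⇒ epoxide reduction/Wittig ⇒ gem-dimethyl cycloheptenone ⇒ one-carbon ring expansion ⇒ RCM ⇒ cis-6-allyl-(S)-carvone.
4. Ring order: right half cyclohexane (bought) → γ-lactone → oxepane; left half cyclohexenone (bought) → cyclopentene → cycloheptenone; the halves are joined last.

Assumption: enantiopure (S)-(+)-carvone and (1S,5S)-(−)-verbenone (bought, or from high-ee (−)-α-pinene) are the chiral starting materials; locants follow the atom order of the target SMILES (C1 = methyl on C2; C2–C11 hydroazulene with C5/C6 ring fusion, C9 carbinol, C10 CMe2; C12–C13 bridge; C14–C19, O20, C21–C24 oxepane–cyclohexane with C15 quaternary, C18 and C24 carbinols).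

## Route

Step 1
Reactants: 1 (S)-(+)-carvone
Product: 3 cis-6-allylcarvone, via trans-6-allylcarvone 2 (not isolated)
Conditions: LiN(iPr)2, THF, −78 °C; allyl bromide, −78 → 0 °C; then LiN(iPr)2, −78 °C; AcOH, −78 °C
Reagents that add atoms: allyl bromide C=CCBr
Why: Kinetic α′-enolate alkylation of the enone puts allyl on C6 (first trans to the C5 isopropenyl group), and re-enolisation followed by kinetic protonation anti to the isopropenyl group inverts C6 so that allyl and isopropenyl are cis, as the cis ring fusion requires (C5 is bought in carvone).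

Step 2
Reactants: 3 cis-6-allylcarvone
Product: 4 bicyclic dienone
Conditions: second-generation Grubbs catalyst RuCl2(=CHPh)(PCy3)(H2IMes) (2 mol%), CH2Cl2, 40 °C
Reagents that add atoms: none
Why: Ring-closing metathesis of the allyl and isopropenyl groups forms the cyclopentene (C5–C9=C8–C7–C6) without touching a stereocentre.

Step 3
Reactants: 4 bicyclic dienone
Product: 6 cycloheptenone, via silyl ketone 5 (not isolated)
Conditions: Me3SiCHN2, BF3·OEt2, CH2Cl2, −78 → −30 °C; then 1 M HCl, THF, 25 °C
Reagents that add atoms: (trimethylsilyl)diazomethane C[Si](C)(C)C=[N+]=[N-]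
Why: Lewis-acid-promoted diazoalkane homologation (Tiffeneau–Demjanov type) inserts C10 between the carbonyl carbon and the sp3 ring-fusion carbon C6, which is expected to migrate, with retention, in preference to the conjugated alkenyl carbon, so the cis fusion is kept, and protodesilylation gives the ketone.

Step 4
Reactants: 6 cycloheptenone
Product: 8 gem-dimethyl cycloheptenone, via monomethyl ketone 7 (not isolated)
Conditions: LiN(iPr)2, THF, −78 °C, MeI; then LiN(iPr)2, HMPA, −78 → 0 °C, MeI
Reagents that add atoms: iodomethane CI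
Why: Two kinetic α′-enolate methylations at C10 (the other α-carbon is the alkene carbon C2) install the gem-dimethyl group, and no stereocentre is formed.

Step 5
Reactants: 8 gem-dimethyl cycloheptenone
Product: 9 epoxy enone
Conditions: mCPBA, NaHCO3, CH2Cl2, 0 °C
Reagents that add atoms: meta-chloroperoxybenzoic acid OOC(=O)c1cccc(Cl)c1
Why: Prilezhaev epoxidation is chemoselective for the electron-rich trisubstituted cyclopentene over the enone and occurs on the convex face of the cis-fused bicycle (the face of H5/H6), which fixes the C9–O configuration.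

Step 6
Reactants: 9 epoxy enone
Product: 10 epoxy diene
Conditions: Ph3PCH3Br, KOtBu, toluene, 90 °C
Reagents that add atoms: methyltriphenylphosphonium bromide C[P+](c1ccccc1)(c1ccccc1)c1ccccc1.[Br-]
Why: Wittig methylenation of the hindered enone carbonyl gives the semicyclic 1,3-diene C12=C11–C2=C3 without affecting a stereocentre.

Step 7
Reactants: 10 epoxy diene
Product: 11 dienol
Conditions: LiBHEt3, THF, 0 → 65 °C
Reagents that add atoms: none
Why: SN2 hydride opening of the trisubstituted epoxide at the less substituted C8 leaves the oxygen on C9 as the tertiary alcohol in the configuration set in step 5.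

Step 8
Reactants: 12 (1S,5S)-(−)-verbenone
Product: 14 bicyclic keto ester, via bromomagnesium enolate 13 (not isolated)
Conditions: but-3-enylMgBr, CuBr·SMe2 (10 mol%), THF, −40 °C; then HMPA, BrCH2CO2Me, −40 → 0 °C
Reagents that add atoms: but-3-enylmagnesium bromide C=CCC[Mg]Br; methyl bromoacetate COC(=O)CBr
Why: Copper-catalysed conjugate addition occurs anti to the gem-dimethyl bridge and creates the quaternary C15 (methyl cis, butenyl trans to the bridge carbon on C21), and the regiodefined enolate (the bridgehead side cannot enolise) is C-alkylated at C14, whose configuration is corrected in step 9.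

Step 9
Reactants: 14 bicyclic keto ester
Product: 15 chloro keto ester
Conditions: HCl (g), AcOH–CH2Cl2, 0 → 25 °C
Reagents that add atoms: hydrogen chloride Cl
Why: Acid-promoted fragmentation of the ketone-activated cyclobutane bond (pinane to p-menthane ring opening) gives the tertiary chloride on the carbon attached to C21 without touching C21, and acid-catalysed enolisation equilibrates C14 to the equatorial CH2CO2Me epimer, cis to the C15 methyl.

Step 10
Reactants: 15 chloro keto ester
Product: 17 chloro γ-lactone, via hydroxy ester 16 (not isolated)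
Conditions: MeMgBr, CeCl3, THF, −78 °C; then aq. NH4Cl, 25 °C
Reagents that add atoms: methylmagnesium bromide C[Mg]Br
Why: Cerium-mediated Grignard addition is ketone-selective and equatorial because the axial C15 methyl blocks axial attack, which gives the axial C24 oxygen (C24 set), and this lactonises onto the cis CH2CO2Me group (γ-keto ester to γ-lactone).

Step 11
Reactants: 17 chloro γ-lactone
Product: 18 hydroperoxide
Conditions: H2O2 (anhydrous, Et2O), AgOCOCF3, 0 °C
Reagents that add atoms: hydrogen peroxide OO
Why: Silver-assisted SN1 perhydrolysis of the tertiary chloride gives the tertiary hydroperoxide, and no stereocentre is involved.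

Step 12
Reactants: 18 hydroperoxide
Product: 21 isopropenyl ether, via peroxy trifluoroacetate 19 (not isolated), via trifluoroacetoxy ketal 20 (not isolated)
Conditions: (CF3CO)2O, iPr2NEt, CH2Cl2, −40 → 25 °C
Reagents that add atoms: none
Why: Criegee rearrangement of the perester moves C21 from carbon to oxygen with retention (secondary alkyl migrates in preference to methyl), and base-induced loss of trifluoroacetic acid from the acetone-derived ketal ester gives the enol ether.

Step 13
Reactants: 21 isopropenyl ether
Product: 22 cyclic enol ether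
Conditions: second-generation Grubbs catalyst RuCl2(=CHPh)(PCy3)(H2IMes) (10 mol%), toluene, 80 °C
Reagents that add atoms: none
Why: Enol ether–olefin ring-closing metathesis closes the seven-membered ring and forms the C18=C19 bond, with no stereocentre formed.

Step 14
Reactants: 22 cyclic enol ether
Product: 24 hydroxy γ-lactone, via enol-ether epoxide 23 (not isolated)
Conditions: dimethyldioxirane, CH2Cl2–acetone, −78 → 0 °C; then AlMe3, CH2Cl2, −78 → 0 °C
Reagents that add atoms: dimethyldioxirane CC1(C)OO1; trimethylaluminium C[Al](C)C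
Why: Epoxidation of the enol ether occurs anti to the axial C15 methyl (setting C18), and AlMe3 opens the epoxide at the ketal carbon C19 with methyl transfer (glycal-epoxide C-methylation), giving the gem-dimethyl ether and the C18 alcohol while the lactone is untouched at low temperature.

Step 15
Reactants: 24 hydroxy γ-lactone; 11 dienol
Product: 26 target, via caesium carboxylate 25 (not isolated)
Conditions: CsOH·H2O, THF–H2O, 40 °C, evaporate; then 11 (1.5 equiv), Ir[dF(CF3)ppy]2(dtbbpy)PF6 (2 mol%), CrCl3(thf)3 (10 mol%), 4,4′-di-tert-butyl-2,2′-bipyridine (12 mol%), DMF–H2O (20:1), 450 nm LEDs, 25 °C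
Reagents that add atoms: none
Why: Proposed new method: photoredox/chromium dual-catalysed decarboxylative 1,2-hydroalkylation of a 1,3-diene, in which the excited iridium photocatalyst oxidises carboxylate 25 to a primary C13 radical (loss of CO2) that adds to the unsubstituted diene terminus C12 to form the C12–C13 bond, the allyl radical is trapped by divalent chromium (regenerated from trivalent chromium by the reduced photocatalyst) as an allylchromium bound at the less hindered C3 terminus on the convex face, and protonolysis by chromium-bound water through a closed six-membered SE2′ transition state delivers H to C11 on that same face (cis to H5/H6) and leaves the C2=C3 alkene; the closest known reactions are the photoredox/chromium three-component dialkylation of 1,3-dienes with aldehydes and decarboxylative Giese additions.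

## Compound list

1 | (S)-(+)-carvone [(5S)-2-methyl-5-(prop-1-en-2-yl)cyclohex-2-en-1-one] | CC1=CC[C@H](C(C)=C)CC1=O | starting material
2 | trans-6-allylcarvone [(5S,6R)-6-allyl-2-methyl-5-(prop-1-en-2-yl)cyclohex-2-en-1-one] | CC1=CC[C@H](C(C)=C)[C@@H](CC=C)C1=O | intermediate
3 | cis-6-allylcarvone [(5S,6S)-isomer] | CC1=CC[C@H](C(C)=C)[C@H](CC=C)C1=O | intermediate
4 | bicyclic dienone [(3aS,7aS)-3,6-dimethyl-1,3a,4,7a-tetrahydro-7H-inden-7-one, cis ring fusion] | CC1=CC[C@H]2[C@H](CC=C2C)C1=O | intermediate
5 | silyl ketone [C10-trimethylsilyl derivative of 6, both C10 epimers] | CC1=CC[C@H]2[C@H](CC=C2C)C([Si](C)(C)C)C1=O | intermediate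
6 | cycloheptenone [(3aS,8aR)-3,6-dimethyl-1,3a,4,7,8,8a-hexahydroazulen-7-one, cis ring fusion; C11 ketone, C2=C3, C8=C9] | CC1=CC[C@H]2[C@H](CC=C2C)CC1=O | intermediate
7 | monomethyl ketone [C10-methyl derivative of 6, both C10 epimers] | CC1=CC[C@H]2[C@H](CC=C2C)C(C)C1=O | intermediate
8 | gem-dimethyl cycloheptenone [(3aS,8aS)-3,6,8,8-tetramethyl-1,3a,4,7,8,8a-hexahydroazulen-7-one] | CC1=CC[C@H]2[C@H](CC=C2C)C(C)(C)C1=O | intermediate
9 | epoxy enone [C8–C9 epoxide of 8, oxygen on the face of H5/H6] | CC1=CC[C@H]2[C@H](C[C@H]3[C@]2(C)O3)C(C)(C)C1=O | intermediate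
10 | epoxy diene [C11 methylene analogue of 9] | CC1=CC[C@H]2[C@H](C[C@H]3[C@]2(C)O3)C(C)(C)C1=C | intermediate
11 | dienol [hydroazulene half: C9 tertiary alcohol with OH cis to H5/H6, C2=C3, exocyclic C11=C12H2] | CC1=CC[C@H]2[C@H](CC[C@]2(C)O)C(C)(C)C1=C | intermediate
12 | (1S,5S)-(−)-verbenone [4,6,6-trimethylbicyclo[3.1.1]hept-3-en-2-one] | CC1=CC(=O)[C@H]2C[C@@H]1C2(C)C | starting material
13 | bromomagnesium enolate [1,4-adduct of 12, butenyl anti to the CMe2 bridge] | C[C@]1(CCC=C)C=C(O[Mg]Br)[C@H]2C[C@@H]1C2(C)C | intermediate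
14 | bicyclic keto ester [methyl 2-[4-(but-3-enyl)-4,6,6-trimethyl-2-oxobicyclo[3.1.1]heptan-3-yl]acetate, butenyl anti to the CMe2 bridge, both epimers at the acetate-bearing carbon] | C[C@]1(CCC=C)C(CC(=O)OC)C(=O)[C@H]2C[C@@H]1C2(C)C | intermediate
15 | chloro keto ester [methyl 2-[2-(but-3-enyl)-3-(2-chloropropan-2-yl)-2-methyl-6-oxocyclohexyl]acetate; CH2CO2Me, ring methyl and CMe2Cl mutually cis, butenyl trans] | COC(=O)C[C@H]1[C@](C)(CCC=C)[C@@H](C(C)(C)Cl)CCC1=O | intermediate
16 | hydroxy ester [C24 tertiary alcohol of 15, OH cis to CH2CO2Me and to the C15 methyl] | COC(=O)C[C@H]1[C@](C)(CCC=C)[C@@H](C(C)(C)Cl)CC[C@@]1(C)O | intermediate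
17 | chloro γ-lactone [cis-fused lactone C13–C(=O)–O–C24 of 16] | O=C3C[C@H]1[C@](C)(CCC=C)[C@@H](C(C)(C)Cl)CC[C@@]1(C)O3 | intermediate
18 | hydroperoxide [17 with CMe2OOH on C21] | O=C3C[C@H]1[C@](C)(CCC=C)[C@@H](C(C)(C)OO)CC[C@@]1(C)O3 | intermediate
19 | peroxy trifluoroacetate [O-trifluoroacetyl derivative of 18] | O=C3C[C@H]1[C@](C)(CCC=C)[C@@H](C(C)(C)OOC(=O)C(F)(F)F)CC[C@@]1(C)O3 | intermediate
20 | trifluoroacetoxy ketal [C21–O–CMe2–OCOCF3] | O=C3C[C@H]1[C@](C)(CCC=C)[C@@H](OC(C)(C)OC(=O)C(F)(F)F)CC[C@@]1(C)O3 | intermediate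
21 | isopropenyl ether [C21–O–C(CH3)=CH2, butenyl on C15] | O=C3C[C@H]1[C@](C)(CCC=C)[C@@H](OC(C)=C)CC[C@@]1(C)O3 | intermediate
22 | cyclic enol ether [oxepene O20–C19(CH3)=C18H, trans-fused to the cyclohexane, γ-lactone retained] | O=C3C[C@H]1[C@]2(C)CCC=C(C)O[C@H]2CC[C@@]1(C)O3 | intermediate
23 | enol-ether epoxide [C18–C19 epoxide anti to the C15 methyl] | O=C3C[C@H]1[C@]2(C)CC[C@@H]4O[C@]4(C)O[C@H]2CC[C@@]1(C)O3 | intermediate
24 | hydroxy γ-lactone [oxepane–cyclohexane half: C18 OH, C19 gem-dimethyl, lactone C13–C(=O)–O–C24] | O=C3C[C@H]1[C@]2(C)CC[C@H](O)C(C)(C)O[C@H]2CC[C@@]1(C)O3 | intermediate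
25 | caesium carboxylate [ring-opened salt of 24, C13H2–CO2Cs, free C24 OH] | [Cs+].[O-]C(=O)C[C@H]1[C@]2(C)CC[C@H](O)C(C)(C)O[C@H]2CC[C@@]1(C)O | intermediate
26 | target CNP0183476.2 | CC1=CC[C@H]2[C@H](CC[C@]2(C)O)C(C)(C)[C@@H]1CC[C@H]1[C@]2(C)CC[C@H](O)C(C)(C)O[C@H]2CC[C@@]1(C)O | target

## Step count and risks

Total: 15 steps (7 to dienol 11, 7 to lactone 24, 1 union). Longest linear sequence: 8 steps (from either starting material).

Steps most likely to fail:

1. Step 15 (new chromium-mediated diene hydroalkylation). Risks are inefficient capture of the allyl radical and the wrong regio- or facial selectivity in the protonation. The fallback sets C11 first and makes the bond by a known nickel/photoredox decarboxylative alkyl–alkyl coupling. It sets out from 11: hydroboration with 9-BBN from the convex face gives the alkylborane F1, NaOH/H2O2 gives the primary alcohol F2, and CBr4/PPh3 gives the primary bromide F3. F3 is then coupled with caesium carboxylate 25 (from 24) under NiCl2·glyme, 4,4′-dimethoxy-2,2′-bipyridine, Ir[dF(CF3)ppy]2(dtbbpy)PF6 and blue light, and the route is rejoined at 26.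

2. Step 3 (ring expansion). The alkenyl carbon could migrate instead of C6. The fallback masks the enone so that only C6 can migrate. It sets out from 4: H2O2/NaOH gives the epoxy ketone F4, Me3SiCHN2/BF3·OEt2 gives the silyl ketone F5, and aqueous HCl gives the epoxy cycloheptanone F6. SmI2/MeOH then gives the β-hydroxy ketone F7, and MsCl/Et3N followed by DBU returns to the route at 6.

3. Step 12 (Criegee rearrangement with elimination). The ketal ester may hydrolyse or fail to eliminate cleanly. The fallback separates oxygen insertion from enol ether formation. It sets out from 18: BF3·OEt2-promoted Hock rearrangement and aqueous work-up give the C21 alcohol F8, 2-methoxypropene/PPTS gives the mixed ketal F9, and TMSOTf/iPr2NEt eliminates the methoxy group to return at 21.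

Further compounds
F1 | step 15 | alkylborane [B-alkyl-9-borabicyclo[3.3.1]nonane of 11, boron on C12, H11 cis to H5/H6] | CC1=CC[C@H]2[C@H](CC[C@]2(C)O)C(C)(C)[C@@H]1CB1C2CCCC1CCC2
F2 | step 15 | primary alcohol [C12–OH] | CC1=CC[C@H]2[C@H](CC[C@]2(C)O)C(C)(C)[C@@H]1CO
F3 | step 15 | primary bromide [C12–Br] | CC1=CC[C@H]2[C@H](CC[C@]2(C)O)C(C)(C)[C@@H]1CBr
F4 | step 3 | epoxy ketone [C2–C3 epoxide of 4, epoxide configuration not defined] | CC12OC1C[C@H]3[C@H](CC=C3C)C2=O
F5 | step 3 | silyl ketone [ring-expanded, C10-trimethylsilyl, both C10 epimers] | CC12OC1C[C@H]3[C@H](CC=C3C)C([Si](C)(C)C)C2=O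
F6 | step 3 | epoxy cycloheptanone | CC12OC1C[C@H]3[C@H](CC=C3C)CC2=O
F7 | step 3 | β-hydroxy ketone [C3–OH, C2–H] | CC1C(O)C[C@H]2[C@H](CC=C2C)CC1=O
F8 | step 12 | C21 alcohol [lactone with free C21–OH and butenyl on C15] | O=C3C[C@H]1[C@](C)(CCC=C)[C@@H](O)CC[C@@]1(C)O3
F9 | step 12 | mixed ketal [C21–O–CMe2–OMe] | O=C3C[C@H]1[C@](C)(CCC=C)[C@@H](OC(C)(C)OC)CC[C@@]1(C)O3
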